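**Retrosynthetic overview** (locants follow cyclohepta[b]furan-2-one numbering, C3a to C8a; C1' is the side-chain carbon on C7)
1. The (Z)-enone and the C5 ketone come from a last-step double oxidation of a diol, itself made by Ni/Cr coupling of a C7 aldehyde with (Z)-1-iodopropene (fragment 3, from propyne).
2. The trans C7-OH / C8 isovalerate pair comes from titanium-directed opening at C8 of a C7–C8 epoxy alcohol by isovaleric acid, after asymmetric epoxidation of a C7-hydroxymethyl cycloheptene.
3. The seven-membered ring is formed second, by ring-closing metathesis that makes C7=C8.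
4. The key union (C5–C6 bond, C6 stereocentre) is a ruthenium-catalysed C–H coupling of the primary alcohol of lactone fragment 1 with 2-(silyloxymethyl)butadiene (fragment 2, from methyl acrylate and formaldehyde).
5. The lactone ring is formed first (C3a/C8a), by chromium-catalysed asymmetric allylation–lactonisation of acrolein with a Morita–Baylis–Hillman-derived allylic bromide.

Assumption: 4-methoxybenzyl alcohol, silyl chlorides, NBS, iodine, tert-butyl hydroperoxide and the methyl Wittig salt are treated as reagents; the carbinol centres at C5 and C1' are temporary and are oxidised away in the last step.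

**Fragment 1 (lactone alcohol)**

Step 1
Reactants: 1 acrolein (prop-2-enal)
Product: 2 3-[(4-methoxybenzyl)oxy]propanal
Conditions: 4-MeOC6H4CH2OH (1.0 equiv), ClCH2CO2H (10 mol %), NaOH (10 mol %), AcOH (30 mol %), neat, 40 °C, 72 h
Reagents that add atoms: 4-methoxybenzyl alcohol, COc1ccc(CO)cc1
Why: Buffered oxa-Michael addition of the benzylic alcohol to the enal gives the β-alkoxy aldehyde; no stereocentre is formed.

Step 2
Reactants: 2 3-[(4-methoxybenzyl)oxy]propanal, 3 methyl acrylate
Product: 4 methyl 2-{1-hydroxy-3-[(4-methoxybenzyl)oxy]propyl}prop-2-enoate (racemic)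
Conditions: DABCO (0.5 equiv), 3 (3 equiv, neat), rt, 5 d
Reagents that add atoms: none
Why: Morita–Baylis–Hillman reaction (the ammonium enolate of the acrylate adds to the aldehyde, then the amine is eliminated); the carbinol centre is racemic and is erased in step 3.

Step 3
Reactants: 4 methyl 2-{1-hydroxy-3-[(4-methoxybenzyl)oxy]propyl}prop-2-enoate
Product: 5 methyl (2Z)-2-(bromomethyl)-5-[(4-methoxybenzyl)oxy]pent-2-enoate
Conditions: NBS, Me2S, CH2Cl2, 0 °C → rt
Reagents that add atoms: N-bromosuccinimide, O=C1CCC(=O)N1Br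
Why: Corey–Kim-type activation of the allylic alcohol as an alkoxysulfonium salt and SN2' displacement by bromide give the thermodynamically preferred trisubstituted (Z)-bromide (chain trans to the ester).

Step 4
Reactants: 5 methyl (2Z)-2-(bromomethyl)-5-[(4-methoxybenzyl)oxy]pent-2-enoate, 1 acrolein
Product: 8 (4S,5S)-5-ethenyl-4-{2-[(4-methoxybenzyl)oxy]ethyl}-3-methylideneoxolan-2-one, via silyl ether 6 (not isolated), via hydroxy ester 7 (not isolated)
Conditions: CrCl2 (10 mol %), carbazole bis(oxazoline) ligand (12 mol %, enantiomer that gives (4S,5S)-8), Mn (2 equiv), TMSCl (1.5 equiv), 1 (2 equiv), THF, 0 °C → rt; then dilute aq. HCl, THF, rt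
Reagents that add atoms: none
Why: Catalytic asymmetric Nozaki–Hiyama–Kishi allylation followed by lactonisation, in which the 2-(methoxycarbonyl)allylchromium from 5 keeps its γ-substituent cis to the CH2Cr carbon and adds through a closed chair to give the syn adduct (hence the cis-4,5-lactone) while the chromium–bis(oxazoline) complex selects the aldehyde face and so fixes both new centres as (4S,5S) (one calibration run settles which ligand antipode is used).

Step 5
Reactants: 8 (4S,5S)-5-ethenyl-4-{2-[(4-methoxybenzyl)oxy]ethyl}-3-methylideneoxolan-2-one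
Product: 9 (4S,5S)-5-ethenyl-4-(2-hydroxyethyl)-3-methylideneoxolan-2-one
Conditions: DDQ, CH2Cl2/pH 7 buffer (10:1), 0 °C → rt
Reagents that add atoms: none
Why: Oxidative cleavage of the 4-methoxybenzyl ether (hydride abstraction by DDQ, hydrolysis of the oxocarbenium ion) frees the primary alcohol without touching the lactone or the alkenes.

**Fragment 2 (diene)**

Step 6
Reactants: 3 methyl acrylate, 10 formaldehyde
Product: 11 methyl 2-(hydroxymethyl)prop-2-enoate
Conditions: DABCO, 37% aq. HCHO, 1,4-dioxane, rt, 48 h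
Reagents that add atoms: none
Why: Morita–Baylis–Hillman reaction of the acrylate with formaldehyde; no stereocentre.

Step 7
Reactants: 11 methyl 2-(hydroxymethyl)prop-2-enoate
Product: 12 methyl 2-{[(tert-butyldimethylsilyl)oxy]methyl}prop-2-enoate
Conditions: TBSCl, imidazole, CH2Cl2, 0 °C → rt
Reagents that add atoms: tert-butyldimethylsilyl chloride, CC(C)(C)[Si](C)(C)Cl
Why: Standard silylation of a primary alcohol, which masks the hydroxyl that would otherwise compete in the alcohol coupling of step 13.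

Step 8
Reactants: 12 methyl 2-{[(tert-butyldimethylsilyl)oxy]methyl}prop-2-enoate
Product: 13 2-{[(tert-butyldimethylsilyl)oxy]methyl}prop-2-en-1-ol
Conditions: i-Bu2AlH (2.2 equiv), CH2Cl2, −78 → 0 °C; aq. potassium sodium tartrate
Reagents that add atoms: none
Why: 1,2-Reduction of the α,β-unsaturated ester by the aluminium hydride gives the allylic alcohol without conjugate reduction.

Step 9
Reactants: 13 2-{[(tert-butyldimethylsilyl)oxy]methyl}prop-2-en-1-ol
Product: 14 2-{[(tert-butyldimethylsilyl)oxy]methyl}prop-2-enal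
Conditions: MnO2 (10 equiv), CH2Cl2, rt
Reagents that add atoms: none
Why: MnO2 oxidises the allylic alcohol selectively to the enal under neutral conditions.

Step 10
Reactants: 14 2-{[(tert-butyldimethylsilyl)oxy]methyl}prop-2-enal
Product: 15 2-{[(tert-butyldimethylsilyl)oxy]methyl}buta-1,3-diene
Conditions: Ph3PCH3Br, n-BuLi, THF, 0 °C; then 14, −78 °C → rt
Reagents that add atoms: methyltriphenylphosphonium bromide, C[P+](c1ccccc1)(c1ccccc1)c1ccccc1.[Br-]
Why: Wittig methylenation of the enal gives the 2-substituted 1,3-diene; the non-stabilised ylide adds 1,2.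

**Fragment 3 ((Z)-vinyl iodide)**

Step 11
Reactants: 16 propyne
Product: 18 1-iodoprop-1-yne, via prop-1-ynyllithium 17 (not isolated)
Conditions: n-BuLi, THF, −78 °C; then I2, −78 °C → rt
Reagents that add atoms: iodine, II
Why: Deprotonation of the terminal alkyne and iodination of the lithium acetylide.

Step 12
Reactants: 18 1-iodoprop-1-yne
Product: 19 (1Z)-1-iodoprop-1-ene
Conditions: KO2CN=NCO2K, AcOH, MeOH/pyridine, rt
Reagents that add atoms: none
Why: Diimide generated in the flask transfers both hydrogens to one face of the alkyne in a concerted step, which gives the (Z)-iodoalkene.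

**Assembly**

Step 13
Reactants: 9 (4S,5S)-5-ethenyl-4-(2-hydroxyethyl)-3-methylideneoxolan-2-one, 15 2-{[(tert-butyldimethylsilyl)oxy]methyl}buta-1,3-diene
Product: 21 (4S,5S)-4-[(2S,3R)-4-{[(tert-butyldimethylsilyl)oxy]methyl}-2-hydroxy-3-methylpent-4-en-1-yl]-5-ethenyl-3-methylideneoxolan-2-one, via aldehyde 20 (not isolated)
Conditions: RuH2(CO)(PPh3)3 (5 mol %), (S)-SEGPHOS (5 mol %), 3,3'-diaryl-H8-BINOL phosphoric acid (10 mol %), 15 (3 equiv), THF, 95 °C, sealed tube
Reagents that add atoms: none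
Why: Proposed new method: a redox-neutral ruthenium-catalysed C–H coupling of a primary alcohol with a 2-(silyloxymethyl)butadiene, in which β-hydride elimination from the ruthenium alkoxide of 9 breaks the C5–H bond to give aldehyde 20 and Ru–H, Ru–H adds to the unsubstituted vinyl terminus of 15 to give the 2-substituted (E)-σ-crotylruthenium (methyl trans to CH2Ru), and this adds to 20 through a closed chair inside the chiral bisphosphine/phosphate pocket to form the C5–C6 bond anti and set C6 (R) and C5 (S) under catalyst control (ligand antipode chosen accordingly); the closest known reaction type is the ruthenium-catalysed anti-crotylation of primary alcohols with butadiene and the related coupling of 2-silylbutadienes and isoprene, which has not been shown for a 2-(alkoxymethyl)diene or beside an α-methylene lactone.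

Step 14
Reactants: 21 (4S,5S)-4-[(2S,3R)-4-{[(tert-butyldimethylsilyl)oxy]methyl}-2-hydroxy-3-methylpent-4-en-1-yl]-5-ethenyl-3-methylideneoxolan-2-one
Product: 22 (3aS,5S,6R,8aS)-7-{[(tert-butyldimethylsilyl)oxy]methyl}-5-hydroxy-6-methyl-3-methylidene-3,3a,4,5,6,8a-hexahydro-2H-cyclohepta[b]furan-2-one
Conditions: second-generation Grubbs catalyst, (H2IMes)(PCy3)Cl2Ru=CHPh (8 mol %), CH2Cl2 (high dilution), 40 °C
Reagents that add atoms: none
Why: Ring-closing metathesis between the vinyl group and the 1,1-disubstituted alkene closes the seven-membered ring as its trisubstituted C7=C8 olefin with loss of ethene; the electron-poor methylene lactone is a poor metathesis partner and no stereocentre is touched.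

Step 15
Reactants: 22 (3aS,5S,6R,8aS)-7-{[(tert-butyldimethylsilyl)oxy]methyl}-5-hydroxy-6-methyl-3-methylidene-3,3a,4,5,6,8a-hexahydro-2H-cyclohepta[b]furan-2-one
Product: 23 (3aS,5S,6R,8aS)-5-hydroxy-7-(hydroxymethyl)-6-methyl-3-methylidene-3,3a,4,5,6,8a-hexahydro-2H-cyclohepta[b]furan-2-one
Conditions: HF·pyridine, THF/pyridine, 0 °C → rt
Reagents that add atoms: none
Why: Fluoride cleavage of the primary silyl ether under non-basic conditions avoids oxa-Michael addition to the methylene lactone.

Step 16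
Reactants: 23 (3aS,5S,6R,8aS)-5-hydroxy-7-(hydroxymethyl)-6-methyl-3-methylidene-3,3a,4,5,6,8a-hexahydro-2H-cyclohepta[b]furan-2-one
Product: 24 (3aS,5S,6S,7R,8R,8aR)-7,8-epoxy-5-hydroxy-7-(hydroxymethyl)-6-methyl-3-methylideneoctahydro-2H-cyclohepta[b]furan-2-one (oxirane on the face of the lactone oxygen)
Conditions: Ti(OiPr)4 (1.0 equiv), (S,S)-(−)-diethyl tartrate (1.2 equiv), t-BuOOH (2 equiv), 4 Å MS, CH2Cl2, −20 °C
Reagents that add atoms: tert-butyl hydroperoxide, CC(C)(C)OO
Why: Sharpless asymmetric epoxidation of the primary allylic alcohol, in which the (S,S)-tartrate–titanium complex delivers oxygen to the face from which C8→C7→CH2OH runs anticlockwise, that is the face of the lactone oxygen and of the cis homoallylic C5 hydroxyl (which can also bind titanium), setting C7 and C8.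

Step 17
Reactants: 24 (3aS,5S,6S,7R,8R,8aR)-7,8-epoxy-5-hydroxy-7-(hydroxymethyl)-6-methyl-3-methylideneoctahydro-2H-cyclohepta[b]furan-2-one, 25 3-methylbutanoic acid (isovaleric acid)
Product: 26 (3aS,5S,6S,7R,8S,8aR)-5,7-dihydroxy-7-(hydroxymethyl)-6-methyl-3-methylidene-2-oxooctahydro-2H-cyclohepta[b]furan-8-yl 3-methylbutanoate
Conditions: Ti(OiPr)4 (1.5 equiv), 25 (3 equiv), CH2Cl2, 0 °C → rt
Reagents that add atoms: none
Why: Titanium-mediated opening of a 2,3-epoxy alcohol, in which the epoxide is activated in a chelate with the C1' alkoxide and the titanium-bound carboxylate attacks the distal secondary carbon C8 from the face opposite the epoxide oxygen (SN2, inversion), giving the trans C7-hydroxy/C8-acyloxy arrangement with C7 retained.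

Step 18
Reactants: 26 (3aS,5S,6S,7R,8S,8aR)-5,7-dihydroxy-7-(hydroxymethyl)-6-methyl-3-methylidene-2-oxooctahydro-2H-cyclohepta[b]furan-8-yl 3-methylbutanoate
Product: 27 (3aS,5S,6S,7S,8S,8aR)-7-formyl-5,7-dihydroxy-6-methyl-3-methylidene-2-oxooctahydro-2H-cyclohepta[b]furan-8-yl 3-methylbutanoate
Conditions: TEMPO (20 mol %), PhI(OAc)2 (1.2 equiv), CH2Cl2, rt
Reagents that add atoms: none
Why: Oxoammonium (TEMPO) oxidation is selective for the primary alcohol over the secondary C5 and tertiary C7 hydroxyls and gives an α-hydroxy aldehyde that has no α-hydrogen to epimerise.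

Step 19
Reactants: 27 (3aS,5S,6S,7S,8S,8aR)-7-formyl-5,7-dihydroxy-6-methyl-3-methylidene-2-oxooctahydro-2H-cyclohepta[b]furan-8-yl 3-methylbutanoate, 19 (1Z)-1-iodoprop-1-ene
Product: 29 (3aS,5S,6S,7R,8S,8aR)-5,7-dihydroxy-7-[(2Z)-1-hydroxybut-2-en-1-yl]-6-methyl-3-methylidene-2-oxooctahydro-2H-cyclohepta[b]furan-8-yl 3-methylbutanoate (both side-chain carbinol epimers), via propenylchromium dichloride 28 (not isolated)
Conditions: CrCl2 (6 equiv), NiCl2 (1 mol %), 19 (3 equiv), DMSO, rt
Reagents that add atoms: none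
Why: Nozaki–Hiyama–Kishi coupling, in which nickel-catalysed activation of the vinyl iodide and transmetalation give an alkenylchromium reagent that adds only to the aldehyde with retention of the Z geometry; the new carbinol centre is formed as a mixture that is removed in step 20.

Step 20
Reactants: 29 (3aS,5S,6S,7R,8S,8aR)-5,7-dihydroxy-7-[(2Z)-1-hydroxybut-2-en-1-yl]-6-methyl-3-methylidene-2-oxooctahydro-2H-cyclohepta[b]furan-8-yl 3-methylbutanoate
Product: 30 (3aS,6R,7S,8S,8aR)-7-[(2Z)-but-2-enoyl]-7-hydroxy-6-methyl-3-methylidene-2,5-dioxooctahydro-2H-cyclohepta[b]furan-8-yl 3-methylbutanoate (CNP0283951.2)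
Conditions: IBX (4 equiv), DMSO, rt, dark
Reagents that add atoms: none
Why: IBX oxidises both secondary alcohols (C5 and the allylic side-chain carbinol) to ketones under neutral conditions without cleaving the tertiary α-hydroxy ketone, epimerising C6 or isomerising the (Z)-enone.

**Compound list**

1 | acrolein (prop-2-enal) | C=CC=O | starting material
2 | 3-[(4-methoxybenzyl)oxy]propanal | O=CCCOCc1ccc(OC)cc1 | intermediate
3 | methyl acrylate | C=CC(=O)OC | starting material
4 | methyl 2-{1-hydroxy-3-[(4-methoxybenzyl)oxy]propyl}prop-2-enoate (racemic) | C=C(C(=O)OC)C(O)CCOCc1ccc(OC)cc1 | intermediate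
5 | methyl (2Z)-2-(bromomethyl)-5-[(4-methoxybenzyl)oxy]pent-2-enoate | COC(=O)/C(CBr)=C/CCOCc1ccc(OC)cc1 | intermediate
6 | methyl (3S,4S)-3-{2-[(4-methoxybenzyl)oxy]ethyl}-2-methylidene-4-[(trimethylsilyl)oxy]hex-5-enoate | COC(=O)C(=C)[C@H](CCOCc1ccc(OC)cc1)[C@@H](O[Si](C)(C)C)C=C | intermediate (not isolated)
7 | methyl (3S,4S)-4-hydroxy-3-{2-[(4-methoxybenzyl)oxy]ethyl}-2-methylidenehex-5-enoate | COC(=O)C(=C)[C@H](CCOCc1ccc(OC)cc1)[C@@H](O)C=C | intermediate (not isolated)
8 | (4S,5S)-5-ethenyl-4-{2-[(4-methoxybenzyl)oxy]ethyl}-3-methylideneoxolan-2-one | C=C1C(=O)O[C@@H](C=C)[C@H]1CCOCc1ccc(OC)cc1 | intermediate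
9 | (4S,5S)-5-ethenyl-4-(2-hydroxyethyl)-3-methylideneoxolan-2-one | C=C1C(=O)O[C@@H](C=C)[C@H]1CCO | intermediate
10 | formaldehyde | C=O | starting material
11 | methyl 2-(hydroxymethyl)prop-2-enoate | C=C(CO)C(=O)OC | intermediate
12 | methyl 2-{[(tert-butyldimethylsilyl)oxy]methyl}prop-2-enoate | C=C(CO[Si](C)(C)C(C)(C)C)C(=O)OC | intermediate
13 | 2-{[(tert-butyldimethylsilyl)oxy]methyl}prop-2-en-1-ol | C=C(CO)CO[Si](C)(C)C(C)(C)C | intermediate
14 | 2-{[(tert-butyldimethylsilyl)oxy]methyl}prop-2-enal | C=C(C=O)CO[Si](C)(C)C(C)(C)C | intermediate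
15 | 2-{[(tert-butyldimethylsilyl)oxy]methyl}buta-1,3-diene | C=CC(=C)CO[Si](C)(C)C(C)(C)C | intermediate
16 | propyne | CC#C | starting material
17 | prop-1-ynyllithium | CC#C[Li] | intermediate (not isolated)
18 | 1-iodoprop-1-yne | CC#CI | intermediate
19 | (1Z)-1-iodoprop-1-ene | C/C=C\I | intermediate
20 | [(2S,3S)-2-ethenyl-4-methylidene-5-oxooxolan-3-yl]acetaldehyde | C=C1C(=O)O[C@@H](C=C)[C@H]1CC=O | intermediate (not isolated)
21 | (4S,5S)-4-[(2S,3R)-4-{[(tert-butyldimethylsilyl)oxy]methyl}-2-hydroxy-3-methylpent-4-en-1-yl]-5-ethenyl-3-methylideneoxolan-2-one | C=C1C(=O)O[C@@H](C=C)[C@H]1C[C@H](O)[C@H](C)C(=C)CO[Si](C)(C)C(C)(C)C | intermediate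
22 | (3aS,5S,6R,8aS)-7-{[(tert-butyldimethylsilyl)oxy]methyl}-5-hydroxy-6-methyl-3-methylidene-3,3a,4,5,6,8a-hexahydro-2H-cyclohepta[b]furan-2-one | C=C1C(=O)O[C@@H]2[C@H]1C[C@H](O)[C@H](C)C(CO[Si](C)(C)C(C)(C)C)=C2 | intermediate
23 | (3aS,5S,6R,8aS)-5-hydroxy-7-(hydroxymethyl)-6-methyl-3-methylidene-3,3a,4,5,6,8a-hexahydro-2H-cyclohepta[b]furan-2-one | C=C1C(=O)O[C@@H]2[C@H]1C[C@H](O)[C@H](C)C(CO)=C2 | intermediate
24 | (3aS,5S,6S,7R,8R,8aR)-7,8-epoxy-5-hydroxy-7-(hydroxymethyl)-6-methyl-3-methylideneoctahydro-2H-cyclohepta[b]furan-2-one | C=C1C(=O)O[C@@H]2[C@H]1C[C@H](O)[C@H](C)[C@]3(CO)O[C@H]23 | intermediate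
25 | 3-methylbutanoic acid (isovaleric acid) | CC(C)CC(=O)O | starting material
26 | (3aS,5S,6S,7R,8S,8aR)-5,7-dihydroxy-7-(hydroxymethyl)-6-methyl-3-methylidene-2-oxooctahydro-2H-cyclohepta[b]furan-8-yl 3-methylbutanoate | C=C1C(=O)O[C@@H]2[C@H]1C[C@H](O)[C@H](C)[C@@](O)(CO)[C@H]2OC(=O)CC(C)C | intermediate
27 | (3aS,5S,6S,7S,8S,8aR)-7-formyl-5,7-dihydroxy-6-methyl-3-methylidene-2-oxooctahydro-2H-cyclohepta[b]furan-8-yl 3-methylbutanoate | C=C1C(=O)O[C@@H]2[C@H]1C[C@H](O)[C@H](C)[C@@](O)(C=O)[C@H]2OC(=O)CC(C)C | intermediate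
28 | [(1Z)-prop-1-en-1-yl]chromium dichloride | C/C=C\[Cr](Cl)Cl | intermediate (not isolated)
29 | (3aS,5S,6S,7R,8S,8aR)-5,7-dihydroxy-7-[(2Z)-1-hydroxybut-2-en-1-yl]-6-methyl-3-methylidene-2-oxooctahydro-2H-cyclohepta[b]furan-8-yl 3-methylbutanoate (carbinol epimers) | C=C1C(=O)O[C@@H]2[C@H]1C[C@H](O)[C@H](C)[C@@](O)(C(O)/C=C\C)[C@H]2OC(=O)CC(C)C | intermediate
30 | (3aS,6R,7S,8S,8aR)-7-[(2Z)-but-2-enoyl]-7-hydroxy-6-methyl-3-methylidene-2,5-dioxooctahydro-2H-cyclohepta[b]furan-8-yl 3-methylbutanoate | C=C1C(=O)O[C@@H]2[C@H]1CC(=O)[C@H](C)[C@@](O)(C(=O)/C=C\C)[C@H]2OC(=O)CC(C)C | target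

**Step count**

Total steps: 20. Longest linear sequence: 13 (steps 1–5 then 13–20; the branch 6–10 then 13–20 is equally long; the branch 11–12 joins at step 19).

**Steps most likely to fail**

Step 13 (the new coupling). The ruthenium hydride may reduce or isomerise the α-methylene lactone or the allylic vinyl group, and the anti/facial control on a 2-(silyloxymethyl)diene is untested. The fallback uses known chemistry, sets out from 9 and 14 and comes back at 21. Alcohol 9 is oxidised with IBX to aldehyde 20, which is isolated this time. Enal 14 is treated with MeMgBr to give 3-{[(tert-butyldimethylsilyl)oxy]methyl}but-3-en-2-ol F1, and NBS/Me2S bromination with allylic transposition gives 1-bromo-2-{[(tert-butyldimethylsilyl)oxy]methyl}but-2-ene F2 (any regio- or geometric isomer converges on the same allylchromium). A reagent-controlled Nozaki–Hiyama crotylation of 20 with F2 (CrCl2, chiral sulfonamide ligand, Et3N, THF) then adds through the γ-carbon in a chair, anti-selectively, to give 21.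

Step 17 (epoxide opening). Attack could stray to C7, and Ti(OiPr)4 may move the new ester to the primary hydroxyl. The fallback sets out from 24 and comes back at 27. The primary alcohol of 24 is oxidised first (TEMPO, PhI(OAc)2) to (3aS,5S,6S,7S,8R,8aR)-7,8-epoxy-7-formyl-5-hydroxy-6-methyl-3-methylideneoctahydro-2H-cyclohepta[b]furan-2-one F3. In this α,β-epoxy aldehyde the formyl group deactivates C7, so caesium 3-methylbutanoate (CsO2CCH2CHMe2) with isovaleric acid in DMF at 40 °C opens the epoxide at the β-carbon C8 with inversion and gives 27 directly, with no chelation control needed.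

Step 19 (Ni/Cr coupling). The aldehyde is neopentylic and α-hydroxylated, iodide 19 is volatile, and some Z→E leakage is possible. The fallback sets out from 27 and comes back at 30 by acyl cross-coupling in place of carbonyl addition. Pinnick oxidation (NaClO2, NaH2PO4, 2-methylbut-2-ene) gives (3aS,5S,6S,7S,8S,8aR)-5,7-dihydroxy-6-methyl-3-methylidene-8-[(3-methylbutanoyl)oxy]-2-oxooctahydro-2H-cyclohepta[b]furan-7-carboxylic acid F4. EDC/DMAP/EtSH gives the S-ethyl thioester of that acid F5. A Liebeskind–Srogl coupling (Pd2(dba)3, tri(2-furyl)phosphine, Cu(O2C-2-thienyl)) with (Z)-prop-1-enylboronic acid gives (3aS,5S,6S,7S,8S,8aR)-7-[(2Z)-but-2-enoyl]-5,7-dihydroxy-6-methyl-3-methylidene-2-oxooctahydro-2H-cyclohepta[b]furan-8-yl 3-methylbutanoate F6. IBX oxidation of the remaining C5 alcohol then gives 30.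

**Further compounds**

F1 | step 13 | 3-{[(tert-butyldimethylsilyl)oxy]methyl}but-3-en-2-ol (racemic) | CC(O)C(=C)CO[Si](C)(C)C(C)(C)C
F2 | step 13 | 1-bromo-2-{[(tert-butyldimethylsilyl)oxy]methyl}but-2-ene (E/Z mixture) | CC=C(CBr)CO[Si](C)(C)C(C)(C)C
F3 | step 17 | (3aS,5S,6S,7S,8R,8aR)-7,8-epoxy-7-formyl-5-hydroxy-6-methyl-3-methylideneoctahydro-2H-cyclohepta[b]furan-2-one | C=C1C(=O)O[C@@H]2[C@H]1C[C@H](O)[C@H](C)[C@]3(C=O)O[C@H]23
F4 | step 19 | (3aS,5S,6S,7S,8S,8aR)-5,7-dihydroxy-6-methyl-3-methylidene-8-[(3-methylbutanoyl)oxy]-2-oxooctahydro-2H-cyclohepta[b]furan-7-carboxylic acid | C=C1C(=O)O[C@@H]2[C@H]1C[C@H](O)[C@H](C)[C@@](O)(C(=O)O)[C@H]2OC(=O)CC(C)C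
F5 | step 19 | S-ethyl (3aS,5S,6S,7S,8S,8aR)-5,7-dihydroxy-6-methyl-3-methylidene-8-[(3-methylbutanoyl)oxy]-2-oxooctahydro-2H-cyclohepta[b]furan-7-carbothioate | C=C1C(=O)O[C@@H]2[C@H]1C[C@H](O)[C@H](C)[C@@](O)(C(=O)SCC)[C@H]2OC(=O)CC(C)C
F6 | step 19 | (3aS,5S,6S,7S,8S,8aR)-7-[(2Z)-but-2-enoyl]-5,7-dihydroxy-6-methyl-3-methylidene-2-oxooctahydro-2H-cyclohepta[b]furan-8-yl 3-methylbutanoate | C=C1C(=O)O[C@@H]2[C@H]1C[C@H](O)[C@H](C)[C@@](O)(C(=O)/C=C\C)[C@H]2OC(=O)CC(C)C
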